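**Plan**

1. Retrosynthesis: the phenol is unmasked last. The cyclohexa-2,5-dienone ring is then cut at C4–C5 and at C2=C3, giving an α-methoxy aldehyde (C3, C4 and the side chain) and 1-methoxyhept-6-en-1-yn-3-one (C5, C6, C1, C2 and the allyl group). The aldehyde goes back by a one-carbon cut to an ester, and the ester by the ArCH2–CH2 bond to an aryl bromide and a chiral bromo ester.
2. Enabling feature: in the cross-conjugated ring the quaternary C4 is alpha to C3 (an aldehyde-level CH) and bonded to C5, the beta carbon of the vinylogous ester C5(OMe)=C6–C1=O, while C2 is the alpha' carbon of the C1 ketone. This is a Robinson retron at the oxidation level of an alkoxy-ynone.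
3. Forward: Negishi coupling joins the guaiacyl ring to the chiral three-carbon unit; the ester becomes the α-methoxy aldehyde (methylenation, hydroboration, oxidation); its chiral imine and the ynone are annulated to give the only new ring; desilylation ends the route.
4. Stereochemistry: the side-chain methyl centre is bought with methyl (S)-3-bromo-2-methylpropanoate. The quaternary C4 is set in the annulation by the (S)-1-phenylethylamine auxiliary; both α-epimers of the aldehyde converge through one enamine.

Key step: step 9

Assumption: the facial sense of the auxiliary in step 9 is assigned from the accepted transition-state model for chiral secondary enamines; if the other face reacted, the (R)-amine would be used in the same steps.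
Abbreviation: Ar = 3-methoxy-4-[tri(propan-2-yl)silyloxy]phenyl (TIPS = tri(propan-2-yl)silyl).

**Route**

Step 1
Reactants: 1 4-bromo-2-methoxyphenol
Product: 2 (4-bromo-2-methoxyphenoxy)tri(propan-2-yl)silane
Conditions: TIPSCl, imidazole, DMF, 25 °C
Reagents that add atoms: tri(propan-2-yl)silyl chloride, CC(C)[Si](Cl)(C(C)C)C(C)C
Why: Imidazole-promoted silyl ether formation masks the acidic phenol for the organometallic steps, and the bulky TIPS group should survive base and leave with fluoride at the end.

Step 2
Reactants: 3 methyl (S)-3-bromo-2-methylpropanoate; 2 (4-bromo-2-methoxyphenoxy)tri(propan-2-yl)silane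
Product: 5 methyl (2R)-3-Ar-2-methylpropanoate, via organozinc bromide 4 (not isolated)
Conditions: Zn dust (activated), LiCl, THF, 45 °C; then 2, Pd(OAc)2 (2 mol%), SPhos (2-dicyclohexylphosphino-2',6'-dimethoxybiphenyl, 4 mol%), THF, 25 to 50 °C
Reagents that add atoms: none
Why: LiCl-mediated zinc insertion gives a β-zincated ester whose stereocentre is not the metal-bearing carbon, and Negishi cross-coupling with the aryl bromide under non-basic conditions should join the fragments without epimerisation, so the (R)-methyl centre is bought and not made.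

Step 3
Reactants: 5 methyl (2R)-3-Ar-2-methylpropanoate
Product: 6 {2-methoxy-4-[(2R)-3-methoxy-2-methylbut-3-en-1-yl]phenoxy}tri(propan-2-yl)silane
Conditions: Cp2TiMe2 (2.5 equiv), toluene, 65 °C, dark; work-up on base-washed silica
Reagents that add atoms: dimethyltitanocene Cp2TiMe2, C[Ti](C)(C1C=CC=C1)C1C=CC=C1
Why: Petasis methylenation of the ester carbonyl by the titanium methylidene formed on heating gives the 2-methoxyalkene under non-basic conditions that should leave the neighbouring stereocentre untouched.

Step 4
Reactants: 6 {2-methoxy-4-[(2R)-3-methoxy-2-methylbut-3-en-1-yl]phenoxy}tri(propan-2-yl)silane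
Product: 8 (3R)-4-Ar-2-methoxy-3-methylbutan-1-ol (mixture of C2 epimers), via alkylborane 7 (not isolated)
Conditions: 9-BBN, THF, 0 to 25 °C; then 3 M NaOH, 30% H2O2, 0 °C
Reagents that add atoms: hydrogen peroxide, OO
Why: Hydroboration–oxidation of the 1,1-disubstituted enol ether should place boron on the terminal carbon for steric and electronic reasons and give the primary alcohol; the new C2 centre is left uncontrolled on purpose because step 9 erases it.

Step 5
Reactants: 8 (3R)-4-Ar-2-methoxy-3-methylbutan-1-ol
Product: 9 (3R)-4-Ar-2-methoxy-3-methylbutanal (mixture of C2 epimers)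
Conditions: Dess–Martin periodinane, CH2Cl2, 0 to 25 °C
Reagents that add atoms: none
Why: Dess–Martin oxidation of the primary alcohol should stop cleanly at the α-methoxy aldehyde, and epimerisation at C2 is of no consequence.

Step 6
Reactants: 9 (3R)-4-Ar-2-methoxy-3-methylbutanal; 10 (S)-1-phenylethylamine
Product: 11 (1E,3R)-4-Ar-2-methoxy-3-methyl-N-[(1S)-1-phenylethyl]butan-1-imine (mixture of C2 epimers)
Conditions: MgSO4, CH2Cl2, 25 °C; filtered, concentrated, used crude
Reagents that add atoms: none
Why: Condensation of the aldehyde with the primary amine (imine formation) installs the chiral auxiliary and uses up all free amine before the amine-sensitive ynone is added.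

Step 7
Reactants: 12 pent-4-enoyl chloride
Product: 13 N-methoxy-N-methylpent-4-enamide
Conditions: MeNHOMe·HCl, pyridine, CH2Cl2, 0 to 25 °C
Reagents that add atoms: N,O-dimethylhydroxylamine hydrochloride, CNOC.Cl
Why: Acylation of N,O-dimethylhydroxylamine by the acid chloride gives the Weinreb amide needed for a clean ketone synthesis.

Step 8
Reactants: 14 2-chloro-1,1-dimethoxyethane; 13 N-methoxy-N-methylpent-4-enamide
Product: 16 1-methoxyhept-6-en-1-yn-3-one, via lithium methoxyacetylide 15 (not isolated)
Conditions: LiNEt2 (3.1 equiv, from n-BuLi and Et2NH), THF, −78 to 0 °C; then 13, −78 °C; sat. aq NH4Cl, −78 °C, fast cold work-up; used at once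
Reagents that add atoms: none
Why: Twofold elimination from the chloroacetal and deprotonation should give lithium methoxyacetylide, whose addition to the Weinreb amide stops at the chelated tetrahedral adduct and releases the ynone only on quench (Weinreb ketone synthesis).

Step 9
Reactants: 11 (1E,3R)-4-Ar-2-methoxy-3-methyl-N-[(1S)-1-phenylethyl]butan-1-imine; 16 1-methoxyhept-6-en-1-yn-3-one
Product: 19 (4R)-4-[(2R)-1-Ar-propan-2-yl]-4,5-dimethoxy-2-(prop-2-en-1-yl)cyclohexa-2,5-dien-1-one, via imine Michael adduct 17 (not isolated), via keto aldehyde 18 (not isolated)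
Conditions: 16 (1.3 equiv), THF, 0 to 40 °C; then 20% aq AcOH, 25 °C; then crude 18, NaOMe (0.2 equiv), MeOH, 0 °C (telescoped, no purification between)
Reagents that add atoms: none
Why: Proposed new method: imine 11 equilibrates with its secondary enamine, which erases the configuration of the alpha carbon so that both epimers converge, and the enamine carbon should add to the methoxy-bearing alkyne carbon of the push-pull ynone 16 in an aza-ene-type transition state with internal N–H transfer to give 17 (first bond, quaternary carbon to the future C5), after which aqueous AcOH frees aldehyde 18 and methoxide closes the ring by aldol condensation between the only enolisable CH2 and the non-enolisable aldehyde (second bond, the C2=C3 alkene). The closest known reaction types are the deracemising Michael addition of 1-phenylethylamine imines of alpha-substituted carbonyl compounds to electrophilic alkenes with subsequent Robinson annulation, and the C-addition of N–H enamines to ynones as in the Bohlmann–Rahtz pyridine synthesis; new are the alpha-methoxy aldimine donor and the alkoxy-ynone acceptor, which brings in the C5 methoxy enol ether at the right oxidation level. The single ring closes by a 6-(enolendo)-exo-trig aldol addition followed by E1cB loss of water. The quaternary centre is controlled by the (S)-1-phenylethyl group: with NH cis to OMe in the enamine (the sec-alkyl group turns away from nitrogen) the ynone should approach anti to the phenyl ring, which in the accepted model gives 4R and is matched with the small allylic-strain bias of the neighbouring (R)-methyl centre. The step needs C- instead of N-attack and attack at the oxygen-bearing alkyne carbon, which the cyclic ene-type transition state and the polarisation of the acyl alkynyl ether should secure. The geometry of the new enol ether need not be controlled, because degenerate methoxide addition–elimination equilibrates it and only the isomer with the acyl group cis to the quaternary carbon can cyclise.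

Step 10
Reactants: 19 (4R)-4-[(2R)-1-Ar-propan-2-yl]-4,5-dimethoxy-2-(prop-2-en-1-yl)cyclohexa-2,5-dien-1-one
Product: 20 (4R)-4-[(2R)-1-(4-hydroxy-3-methoxyphenyl)propan-2-yl]-4,5-dimethoxy-2-(prop-2-en-1-yl)cyclohexa-2,5-dien-1-one
Conditions: TBAF (1.1 equiv), AcOH (1.1 equiv), THF, 0 °C
Reagents that add atoms: none
Why: Fluoride cleavage of the aryl silyl ether, buffered with AcOH so that the dienone and the vinylogous ester are not exposed to free base, should release the phenol without touching either stereocentre.

**Compound list**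

1 | 4-bromo-2-methoxyphenol | COc1cc(Br)ccc1O | starting material
2 | (4-bromo-2-methoxyphenoxy)tri(propan-2-yl)silane | COc1cc(Br)ccc1O[Si](C(C)C)(C(C)C)C(C)C | intermediate
3 | methyl (S)-3-bromo-2-methylpropanoate | COC(=O)[C@H](C)CBr | starting material
4 | [(2S)-3-methoxy-2-methyl-3-oxopropyl]zinc bromide | COC(=O)[C@H](C)C[Zn]Br | intermediate (not isolated)
5 | methyl (2R)-3-Ar-2-methylpropanoate | COC(=O)[C@H](C)Cc1ccc(O[Si](C(C)C)(C(C)C)C(C)C)c(OC)c1 | intermediate
6 | {2-methoxy-4-[(2R)-3-methoxy-2-methylbut-3-en-1-yl]phenoxy}tri(propan-2-yl)silane | C=C(OC)[C@H](C)Cc1ccc(O[Si](C(C)C)(C(C)C)C(C)C)c(OC)c1 | intermediate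
7 | 9-[(3R)-4-Ar-2-methoxy-3-methylbutyl]-9-borabicyclo[3.3.1]nonane (C2 epimers) | COC(CB1C2CCCC1CCC2)[C@H](C)Cc1ccc(O[Si](C(C)C)(C(C)C)C(C)C)c(OC)c1 | intermediate (not isolated)
8 | (3R)-4-Ar-2-methoxy-3-methylbutan-1-ol (C2 epimers) | OCC(OC)[C@H](C)Cc1ccc(O[Si](C(C)C)(C(C)C)C(C)C)c(OC)c1 | intermediate
9 | (3R)-4-Ar-2-methoxy-3-methylbutanal (C2 epimers) | O=CC(OC)[C@H](C)Cc1ccc(O[Si](C(C)C)(C(C)C)C(C)C)c(OC)c1 | intermediate
10 | (S)-1-phenylethylamine | C[C@H](N)c1ccccc1 | starting material
11 | (1E,3R)-4-Ar-2-methoxy-3-methyl-N-[(1S)-1-phenylethyl]butan-1-imine (C2 epimers) | C[C@H](/N=C/C(OC)[C@H](C)Cc1ccc(O[Si](C(C)C)(C(C)C)C(C)C)c(OC)c1)c1ccccc1 | intermediate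
12 | pent-4-enoyl chloride | C=CCCC(=O)Cl | starting material
13 | N-methoxy-N-methylpent-4-enamide | C=CCCC(=O)N(C)OC | intermediate
14 | 2-chloro-1,1-dimethoxyethane | COC(CCl)OC | starting material
15 | lithium methoxyacetylide | [Li]C#COC | intermediate (not isolated)
16 | 1-methoxyhept-6-en-1-yn-3-one | C=CCCC(=O)C#COC | intermediate
17 | N-[(1S)-1-phenylethyl] imine of 18, quaternary carbon R, enol ether E/Z not fixed | C[C@H](/N=C/[C@](OC)([C@H](C)Cc1ccc(O[Si](C(C)C)(C(C)C)C(C)C)c(OC)c1)C(OC)=CC(=O)CCC=C)c1ccccc1 | intermediate (not isolated)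
18 | (2S)-2-[(2R)-1-Ar-propan-2-yl]-2,3-dimethoxy-5-oxonona-3,8-dienal, enol ether E/Z not fixed | O=C[C@](OC)([C@H](C)Cc1ccc(O[Si](C(C)C)(C(C)C)C(C)C)c(OC)c1)C(OC)=CC(=O)CCC=C | intermediate (not isolated)
19 | (4R)-4-[(2R)-1-Ar-propan-2-yl]-4,5-dimethoxy-2-(prop-2-en-1-yl)cyclohexa-2,5-dien-1-one | C=CCC1=C[C@](OC)([C@H](C)Cc2ccc(O[Si](C(C)C)(C(C)C)C(C)C)c(OC)c2)C(OC)=CC1=O | intermediate
20 | (4R)-4-[(2R)-1-(4-hydroxy-3-methoxyphenyl)propan-2-yl]-4,5-dimethoxy-2-(prop-2-en-1-yl)cyclohexa-2,5-dien-1-one | C=CCC1=C[C@](OC)([C@H](C)Cc2ccc(O)c(OC)c2)C(OC)=CC1=O | target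

Total step count: 10. Longest linear sequence: 8 steps (1, 2, 3, 4, 5, 6, 9, 10).

**Steps most likely to fail**

1. Step 9 (Proposed new method). What may go wrong: attack of the imine or enamine nitrogen on the ynone in place of carbon; slow bond formation at the crowded alpha carbon; poor facial selectivity because an aldimine holds its N-substituent less firmly than a ketimine; deformylation of the non-enolisable aldehyde by methoxide before the ring closes. The fallback uses known chemistry, sets out from 11 and 13 and comes back at 19. Amide 13 and vinylmagnesium bromide (THF, 0 °C, cold acidic quench) would give hepta-1,6-dien-3-one F1. Imine 11 would add to F1 in the established deracemising Michael addition of chiral imines to vinyl ketones (THF, 25 °C) to give the imine adduct F2. Aqueous AcOH would hydrolyse it to keto aldehyde F3, and NaOMe in MeOH would close it by aldol condensation to the cyclohexenone F4; any C4 epimer would be removed here by chromatography. IBX (DMSO, 70 °C) would dehydrogenate F4 to the cross-conjugated dienone F5. NaOMe in MeOH would add methanol to the unsubstituted C5=C6 enone of F5 to give the 5-methoxy ketone F6. A second IBX dehydrogenation across C5–C6 would give 19.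

2. Step 8. What may go wrong: incomplete elimination to the acetylide, and hydration or hydrolysis of the alkoxy-ynone during quench and isolation. The fallback sets out from 14 and comes back at 16. Lithium methoxyacetylide 15, made from 14 as before, would be added to commercial pent-4-enal (THF, −78 °C) to give 1-methoxyhept-6-en-1-yn-3-ol F7. MnO2 (CH2Cl2, 0 °C) would oxidise F7 to 16 under neutral conditions, with filtration as the only work-up.

3. Step 4. What may go wrong: β-elimination of the β-methoxy alkylborane, and acid-catalysed hydrolysis of the enol ether before it is hydroborated. The fallback sets out from 5 and comes back at 9. i-Bu2AlH (CH2Cl2, −78 °C) would reduce 5 to (2R)-3-Ar-2-methylpropanal F8. 2-Lithio-1,3-dithiane (from 1,3-dithiane and n-BuLi, THF, −78 °C) would add to give the dithianyl carbinol F9. NaH and MeI (THF, 0 to 25 °C) would give the methyl ether F10. MeI and CaCO3 (MeCN/H2O, 45 °C) would unmask aldehyde 9.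

Further compounds
F1 | step 9 | hepta-1,6-dien-3-one | C=CCCC(=O)C=C
F2 | step 9 | N-[(1S)-1-phenylethyl] imine of F3 | C[C@H](/N=C/[C@](OC)([C@H](C)Cc1ccc(O[Si](C(C)C)(C(C)C)C(C)C)c(OC)c1)CCC(=O)CCC=C)c1ccccc1
F3 | step 9 | (2R)-2-[(2R)-1-Ar-propan-2-yl]-2-methoxy-5-oxonon-8-enal | O=C[C@](OC)([C@H](C)Cc1ccc(O[Si](C(C)C)(C(C)C)C(C)C)c(OC)c1)CCC(=O)CCC=C
F4 | step 9 | (4R)-4-[(2R)-1-Ar-propan-2-yl]-4-methoxy-2-(prop-2-en-1-yl)cyclohex-2-en-1-one | C=CCC1=C[C@](OC)([C@H](C)Cc2ccc(O[Si](C(C)C)(C(C)C)C(C)C)c(OC)c2)CCC1=O
F5 | step 9 | (4S)-4-[(2R)-1-Ar-propan-2-yl]-4-methoxy-2-(prop-2-en-1-yl)cyclohexa-2,5-dien-1-one | C=CCC1=C[C@](OC)([C@H](C)Cc2ccc(O[Si](C(C)C)(C(C)C)C(C)C)c(OC)c2)C=CC1=O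
F6 | step 9 | (4R)-4-[(2R)-1-Ar-propan-2-yl]-4,5-dimethoxy-2-(prop-2-en-1-yl)cyclohex-2-en-1-one (C5 epimers) | C=CCC1=C[C@](OC)([C@H](C)Cc2ccc(O[Si](C(C)C)(C(C)C)C(C)C)c(OC)c2)C(OC)CC1=O
F7 | step 8 | 1-methoxyhept-6-en-1-yn-3-ol | C=CCCC(O)C#COC
F8 | step 4 | (2R)-3-Ar-2-methylpropanal | O=C[C@H](C)Cc1ccc(O[Si](C(C)C)(C(C)C)C(C)C)c(OC)c1
F9 | step 4 | (2R)-3-Ar-1-(1,3-dithian-2-yl)-2-methylpropan-1-ol (C1 epimers) | OC(C1SCCCS1)[C@H](C)Cc1ccc(O[Si](C(C)C)(C(C)C)C(C)C)c(OC)c1
F10 | step 4 | 2-[(2R)-3-Ar-1-methoxy-2-methylpropyl]-1,3-dithiane (C1 epimers) | COC(C1SCCCS1)[C@H](C)Cc1ccc(O[Si](C(C)C)(C(C)C)C(C)C)c(OC)c1
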